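**One balance.** E, X and Z together hold the E charged: the noon row at 120 min sums to 101%. So take uptake u as the E charged minus the E found, and take cQ as the charge of Q minus the uptake.

the same everywhere: E 0.10 M
- dawn: Q 0.091 M; run made earlier
- noon: Q 0.12 M; run made earlier
- summer: Q 0.15 M; run made earlier
- epsilon: Q 0.0800 M; time 2.0 h
- alpha: Q 0.100 M; time 2.0 h
- zeta: Q 0.200 M; time 2.0 h

| run | time / min | X / % | Z / % | E / % |
|---|---|---|---|---|
| dawn | 25.0 | 45.0 | 3.1 | 52.3 |
| dawn | 50.0 | 55.1 | 2.3 | 42.3 |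
| dawn | 80.0 | 62.1 | 1.9 | 36.0 |
| dawn | 90.0 | 63.8 | 2.3 | 34.6 |
| dawn | 120 | 67.9 | 1.2 | 31.2 |
| noon | 10.0 | 35.0 | 2.6 | 62.5 |
| noon | 30.0 | 54.6 | 4.4 | 42.0 |
| noon | 60.0 | 67.5 | 5.4 | 28.9 |
| noon | 80.0 | 72.3 | 4.0 | 24.2 |
| noon | 120 | 78.4 | 2.2 | 20.1 |
| summer | 25.0 | 57.5 | 6.7 | 37.0 |
| summer | 50.0 | 70.7 | 7.4 | 23.6 |
| summer | 80.0 | 79.6 | 4.5 | 16.0 |
| summer | 90.0 | 78.4 | 3.6 | 14.9 |
| summer | 120 | 84.2 | 3.7 | 12.8 |

(scatter of a reading: 1 percentage point)



* final X, as a percentage of the E charged, for each flask in turn (epsilon, alpha, zeta)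

**Stall quotient.** Define S as u/E divided by the reckoned cQ, at a stated time 99.1 /M. That value is the noon reading at 120 min. Dawn reads 99.3 /M, about the same. Summer reads 108 /M, which is higher. The asked time equals that reading time, so use S as a value for that time, not as an end point.

**Alpha's curve.** Start from noon's first row. The closed second-order form gives k = 0.477 /M/min. Alpha's charges are equal, so E starts falling at 0.0477 /min of itself. It halves at 21.0 min. Solve the quadratic in S: uptake at 2.0 h is 72.9%. The plain hyperbola crosses that mark at 56.4 min, so expect the knee before then.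

**My reckoning.** Epsilon's uptake is 62.9% and zeta's is 91.5%. Subtract Z read at 120 min in the run nearest in Q charge: dawn for epsilon and alpha, summer for zeta. X comes to 61.7%, 71.7% and 87.8%. Zeta's charge lies beyond summer's, so trust that figure less.

**The forecast.** It gives 62.5%, 72% and 86%. Its own quotient uses X, and of that it says “so it is nearly constant”. Its three figures differ from mine.

**The result.** The flasks give 61.8%, 70.7% and 87.4%.

    Z → L (k = 2.46 × 10⁻⁶ /s)
    2 Q → D (k = 0.00198 /M/s)
    Q + X ⇌ Z (K = 3.59 /M, k = 0.00338 /M/s)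
    E + Q → X (k = 0.00913 /M/s)

At the asked time S reads 93.4 /M in alpha and 138 /M in zeta. In epsilon, 2 Q to D has 85% of its turnover to the asked time behind it by 0.400 h. So epsilon's S counts 0.0174 M of Q, while 0.00269 M stands there at 2.00 h.

The readings stem from a simulated flask for substances that don't exist.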